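## Analysis of the target

The target (29) is a linear tridepside: three benzene rings joined head to tail by two aryl ester bonds, from the ring A carbonyl to O4 of ring B and from the ring B carbonyl to O4 of ring C, ending in the free carboxylic acid of ring C. Rings B and C are both orsellinate units (C1 carboxyl, C2–OH, C3–H, C4–O, C5–H, C6–CH3). Ring A is a 3,4-dihydroxy-6-methoxy-2-methylbenzoyl group: a catechol at C3/C4, a methyl at C2 and a methoxy at C6. There is no stereocentre, so the problem is chemoselectivity among five phenolic hydroxyls, one methyl ether and three carboxyl carbons. The sensitive groups are the two depside esters (activated aryl esters, cleaved or scrambled by alkoxides, amines and hydroxide), the air-sensitive ring A catechol, and the salicylic-type acids, which lose CO2 when heated in acid. The last step therefore has to be neutral. Each acyl carbon that must be esterified sits between two ortho substituents, so both ester bonds are hindered. The strategy rests on ring C: C2–OH and C4–O flank C3–H in a resorcinol pattern, and C1 (carboxyl) with C6 (methyl) form a methyl-substituted acrylate unit. That ring can be put together from an unsaturated diazo ketone carrying C1, C6, C2 and C5 and an ynol ether carrying C3 and C4, with the two oxygens arriving differentiated. Ring B has the same substitution, so the same building block serves twice.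

## Retrosynthetic reasoning

Target 29 is traced back to its tribenzyl derivative 28 by cutting three O–benzyl bonds. Hydrogenolysis is the one unmasking that is neutral, touches neither depside ester and frees the catechol and the acid in the same operation, so every group still protected at the end is chosen to be benzyl.

In 28 the ester between the ring A carbonyl and O4 of ring B is cut, giving acid 26 and phenol 18. This bond goes last because 26 is the most elaborate fragment and because 18 has a single unchelated hydroxyl: its other two hydroxyls are each hydrogen-bonded to an ortho ester carbonyl. The forward reaction must acylate only that oxygen with a di-ortho-substituted acid, without base, which points to a mixed-anhydride activation.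

Phenol 18 comes from its silyl ether 17, and 17 is cut at the ester between the ring B carbonyl and O4 of ring C, giving acid 15 and phenol 14. The silyl group on O4 of 15 prevents self-condensation and becomes the nucleophilic site of the following coupling once removed. The 2-OH of 15 is left free because it is chelated and poorly nucleophilic.

Both 14 and 15 are derived from one compound, 13, which carries a benzyl ester, a free C2–OH and a silylated C4–O. Desilylation gives 14 for ring C, and hydrogenolysis of the ester gives 15 for ring B. One ring-forming reaction thus supplies two of the three rings.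

Ring C of 13 is disconnected at C1–C2, C2–C3, C4–C5 and C5–C6 into diazo ketone 5 and ynol ether 9. The cut is made here because it turns the ring into an acrylate unit (C1=C6 with its ester and methyl) and an oxygenated two-carbon unit (C3–C4), and because it delivers O2 as a free phenol and O4 as a silyl ether. The forward reaction has to generate vinylketene 10 from 5, add 9 across the ketene in one orientation to give cyclobutenone 11, and carry 11 through dienylketene 12 to the arene.

Diazo ketone 5 is traced to methyl ketone 3 by diazo transfer, and 3 to diketone 1 and ylide 2 by Wittig olefination. The textbook route to a diazo ketone, acylation of the parent diazoalkane by an acid chloride of a fumarate-type half ester, is avoided. The doubly activated C=C of such an acid chloride is an excellent dipolarophile and would be consumed as a pyrazoline. Differentiating the two carboxyls of the diacid would also cost steps.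

Ynol ether 9 is cut at the O–Si bond to ynolate 8 and silyl chloride 7, and 8 is obtained by cycloreversion of lithiated isoxazole 6. The bulky silyl group is needed so that silylation occurs at oxygen.

Acid 26 is traced to aldehyde 25 (oxidation), 25 to arene 23 (formylation para to one benzyloxy and ortho to the methoxy group), 23 to catechol 22 (benzylation), 22 to salicylaldehyde 20 (aryl migration to oxygen via formate 21) and 20 to phenol 19 (ortho-formylation at the only free ortho position). Introducing the carboxyl carbon last avoids having to hydroxylate a deactivated benzoate selectively.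

## Alternatives that were turned down

Alternative 1: The ring A carbonyl is disconnected on both sides at once, into aryl iodide A2, carbon monoxide A4 and the didepside phenol A3 (the same compound as 18). In the forward step Pd(OAc)2 and Xantphos would join the three components to give the tribenzyl tridepside A1 (the same compound as 28).
- For: ring A needs no carboxyl group and no acid activation, and the hindered carbonyl is built on palladium instead of by substitution at a di-ortho-substituted acyl derivative. A2 would come from 23 in one iodination, one step fewer than the formylation and oxidation used here. On these points it is stronger.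
- Against: oxidative addition to an electron-rich iodide flanked by methyl and methoxy is slow. The acylpalladium intermediate must be taken up by a weakly nucleophilic phenol, which needs a base; a phenoxide of A3 in a warm basic medium can attack the depside ester already present and scramble it, and A3 offers three hydroxyls.
- Comparison: it forms no ring, so all three arenes and the ester of A3 must still come from conventional chemistry. The chosen strategy offers a ring construction with differentiated oxygens and ester formations under acidic, base-free conditions.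

Alternative 2: Ring C is cut at C1–C6 and C3–C4 into benzyl acetoacetate A6 and ethyl crotonate A7. In the forward step the enolate of A6 adds to A7 and the acetyl methyl then closes onto the crotonate ester, giving the dihydro compound A5, benzyl trans-6-methyl-2,4-dioxocyclohexane-1-carboxylate.
- For: the cheapest reagents, robust classical enolate chemistry, no photochemistry and no diazo compound. On cost and on reliability of the ring-forming step it is stronger than the chosen route.
- Against: an alkoxide base with one benzyl and one ethyl ester invites ester exchange. A5 is at the wrong oxidation level and needs a separate dehydrogenation, in which a cyclic 1,3-dione tends to be halogenated at C3 and C5; removing such halogens reductively would take the benzyl ester as well. The two oxygens emerge equivalent, so ring B would need an extra selective protection of O4. Two stereocentres are made only to be destroyed.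
- Comparison: the chosen strategy reaches the aromatic level directly and gives O2 free and O4 protected without further steps.

Alternative 3: Ring B is cut at C1–C2 and C5–C6. The ring C aryl but-2-ynoate A9 would react with 1-methoxy-1,3-bis(trimethylsilyloxy)buta-1,3-diene A10 in a [4+2] cycloaddition, followed by loss of the alkoxy and silyl groups, to give the didepside A8.
- For: the ester between rings B and C is made early as an unhindered butynoate, which avoids the hindered aryl acid coupling. The orientation follows from the polarised diene, and A8 has O4 of ring B free for ring A. On the ease of the ester bond between rings B and C it is stronger.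
- Against: a methyl-substituted ynoate is a sluggish dienophile and needs heat. The aryl ester is an activated ester with a good phenoxide leaving group, so the ketene acetal end of A10 can add stepwise and expel ring C instead of cycloadding. Aromatisation must lose the alkoxy group and not a silyloxy group.
- Comparison: ring C still has to be obtained separately with O2 and O4 differentiated. Both approaches build one ring, but here one annulation product feeds rings B and C, and the aryl ester bonds are formed only after the ring-forming chemistry.

Key step: step 4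

Remark on the chemistry: the target has no stereocentre; each ring is numbered from its carboxyl-bearing carbon as C1, and the one sp3 centre of transient 11 is racemic and is lost again.

## Route

Step 1
Reactants: 1 2,3-butanedione; 2 benzyl (triphenylphosphoranylidene)acetate
Product: 3 benzyl (2E)-3-methyl-4-oxopent-2-enoate
Conditions: CH2Cl2, 0 °C → rt (1 in excess)
Reagents that add atoms: none
Why: Wittig olefination of one carbonyl of the activated 1,2-diketone by a stabilised ylide; the enone formed is far less electrophilic, so a second olefination should not compete, and the E isomer (ester trans to acetyl) is expected as the more stable product, any Z isomer being equilibrated with catalytic iodine.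

Step 2
Reactants: 3 benzyl (2E)-3-methyl-4-oxopent-2-enoate
Product: 5 benzyl (2E)-5-diazo-3-methyl-4-oxopent-2-enoate, via trifluoroacetyl diketone 4 (not isolated)
Conditions: LiN(SiMe3)2, THF, −78 °C; CF3CO2CH2CF3; aq HCl; then MeSO2N3, Et3N, H2O, MeCN, rt
Reagents that add atoms: methanesulfonyl azide, CS(=O)(=O)N=[N+]=[N-] (the two diazo nitrogens); 2,2,2-trifluoroethyl trifluoroacetate, O=C(OCC(F)(F)F)C(F)(F)F (the CF3CO group, present only in 4)
Why: Detrifluoroacetylative diazo transfer (Regitz-type): kinetic enolisation at the acetyl methyl, the only ketone α-position, and acylation give 4, whose activated methylene takes up N2 from the sulfonyl azide with loss of the trifluoroacetyl group; no diazoalkane meets the electron-poor C=C, so pyrazoline formation is avoided.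

Step 3
Reactants: 6 3-phenylisoxazole; 7 triisopropylsilyl chloride
Product: 9 (triisopropylsilyloxy)ethyne, via lithium ethynolate 8 (not isolated)
Conditions: n-BuLi, THF, −78 → 0 °C; then 7, −78 °C → rt
Reagents that add atoms: n-butyllithium, [Li]CCCC (the lithium, present only in 8)
Why: Lithiation of 6 at C5 followed by cycloreversion of the lithioisoxazole releases benzonitrile and ynolate 8; the bulky silyl chloride should silylate 8 at oxygen, as known for ynolates, giving the ynol silyl ether.

Step 4
Reactants: 5 benzyl (2E)-5-diazo-3-methyl-4-oxopent-2-enoate; 9 (triisopropylsilyloxy)ethyne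
Product: 13 benzyl 2-hydroxy-6-methyl-4-(triisopropylsilyloxy)benzoate, via vinylketene 10 (not isolated), via cyclobutenone 11 (not isolated), via dienylketene 12 (not isolated)
Conditions: hν (300 nm), ClCH2CH2Cl, rt; then 80 °C
Reagents that add atoms: none
Why: Irradiation of 5 expels N2 and the alkenyl group migrates to the diazo carbon (photo-Wolff rearrangement, new bond C5–C6), giving vinylketene 10 in which the ester is trans to the ketene-bearing carbon and so cannot reach the ketene to lactonise. The unsubstituted, nucleophilic carbon of ynol ether 9 attacks the central ketene carbon and the oxygen-bearing carbon closes onto the former diazo carbon, a regioselective [2+2] cycloaddition (bonds C2–C3 and C4–C5) that gives the four-membered ring of 11. Conrotatory 4π opening of 11, which is reversible, breaks the C2–C5 bond and gives dienylketene 12; only the isomer with the alkenyl group turned inward can react on, and the reversibility returns the other one. Ring C then closes by thermal disrotatory 6π electrocyclisation of 12 (bond C1–C2), and the cyclohexadienone formed, whose sp3 carbon lies between the ketone and the ester, should enolise at once to phenol 13. The closest known reaction type is the Danheiser benzannulation in its diazo ketone form, which is established with siloxyalkynes and gives resorcinol monosilyl ethers. No stereocentre is formed. The step needs one orientation in the [2+2] event, secured by the polarisation of the ynol ether, and retention of the E enoate geometry, which keeps the ester on the outside of the cyclising triene; light near 300 nm, where the diazo ketone absorbs, is chosen to limit E/Z isomerisation. The oxygens arrive differentiated, C2–OH free and chelated to the ester, C4–O silylated.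

Step 5
Reactants: 13 benzyl 2-hydroxy-6-methyl-4-(triisopropylsilyloxy)benzoate
Product: 14 benzyl 2,4-dihydroxy-6-methylbenzoate (benzyl orsellinate)
Conditions: Bu4NF, AcOH, THF, 0 °C
Reagents that add atoms: none
Why: Fluoride cleavage of an aryl silyl ether; the acetic acid buffer protonates the phenoxide as it forms, so the ester is not attacked.

Step 6
Reactants: 13 benzyl 2-hydroxy-6-methyl-4-(triisopropylsilyloxy)benzoate
Product: 15 2-hydroxy-6-methyl-4-(triisopropylsilyloxy)benzoic acid
Conditions: H2 (1 atm), Pd/C, EtOAc, rt
Reagents that add atoms: none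
Why: Hydrogenolysis of the benzyl ester; the aryl silyl ether is inert to Pd/C and hydrogen in an aprotic solvent, and the acid is kept at room temperature to avoid decarboxylation.

Step 7
Reactants: 15 2-hydroxy-6-methyl-4-(triisopropylsilyloxy)benzoic acid; 14 benzyl 2,4-dihydroxy-6-methylbenzoate
Product: 17 benzyl 2-hydroxy-4-{[2-hydroxy-6-methyl-4-(triisopropylsilyloxy)benzoyl]oxy}-6-methylbenzoate, via mixed anhydride 16 (not isolated)
Conditions: (CF3CO)2O, toluene, 0 °C → rt
Reagents that add atoms: trifluoroacetic anhydride, O=C(OC(=O)C(F)(F)F)C(F)(F)F (the CF3CO group, present only in 16)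
Why: Depside esterification through the mixed trifluoroacetic anhydride, which suits electron-rich di-ortho-substituted benzoic acids because it reacts with acylium character; the 4-OH of 14 is the only unchelated phenol, and the 2-hydroxyls of both partners are hydrogen-bonded to their carbonyls and should stay free.

Step 8
Reactants: 17 benzyl 2-hydroxy-4-{[2-hydroxy-6-methyl-4-(triisopropylsilyloxy)benzoyl]oxy}-6-methylbenzoate
Product: 18 benzyl 4-[(2,4-dihydroxy-6-methylbenzoyl)oxy]-2-hydroxy-6-methylbenzoate
Conditions: Bu4NF, AcOH, THF, 0 °C
Reagents that add atoms: none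
Why: Buffered fluoride desilylation; the buffer keeps the freed ring B phenoxide from attacking the depside ester.

Step 9
Reactants: 19 4-methoxy-2-methylphenol
Product: 20 2-hydroxy-5-methoxy-3-methylbenzaldehyde
Conditions: (CH2O)n, MgCl2, Et3N, MeCN, reflux
Reagents that add atoms: paraformaldehyde (as formaldehyde), C=O
Why: Casnati–Skattebøl ortho-formylation; the magnesium phenoxide delivers formaldehyde to the ortho position, and only one ortho position is free.

Step 10
Reactants: 20 2-hydroxy-5-methoxy-3-methylbenzaldehyde
Product: 22 5-methoxy-3-methylbenzene-1,2-diol, via aryl formate 21 (not isolated)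
Conditions: H2O2, aq NaOH, 0 °C → rt, N2; then aq HCl
Reagents that add atoms: hydrogen peroxide, OO
Why: Dakin oxidation; the electron-rich aryl group migrates from the peroxide adduct of the aldehyde to oxygen and formate 21 is hydrolysed in the same flask, with exclusion of air to protect the catechol.

Step 11
Reactants: 22 5-methoxy-3-methylbenzene-1,2-diol
Product: 23 1,2-bis(benzyloxy)-5-methoxy-3-methylbenzene
Conditions: BnBr, K2CO3, DMF, rt → 50 °C, N2
Reagents that add atoms: benzyl bromide, BrCc1ccccc1
Why: Twofold Williamson etherification of the catechol; benzyl is chosen so that these ethers fall in the final hydrogenolysis.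

Step 12
Reactants: 23 1,2-bis(benzyloxy)-5-methoxy-3-methylbenzene
Product: 25 3,4-bis(benzyloxy)-6-methoxy-2-methylbenzaldehyde, via iminium salt 24 (not isolated)
Conditions: POCl3, DMF, 0 → 70 °C; then aq NaOAc
Reagents that add atoms: N,N-dimethylformamide, CN(C)C=O (the formyl carbon); water, O (the aldehyde oxygen); phosphoryl chloride, O=P(Cl)(Cl)Cl (the chloride, present only in 24)
Why: Vilsmeier–Haack formylation; attack should occur at the position para to the C1 benzyloxy group and ortho to the methoxy group, as in 1,2,4-trialkoxybenzenes and orcinol diethers, because the other free position lies between two alkoxy groups.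

Step 13
Reactants: 25 3,4-bis(benzyloxy)-6-methoxy-2-methylbenzaldehyde
Product: 26 3,4-bis(benzyloxy)-6-methoxy-2-methylbenzoic acid
Conditions: NaClO2, NaH2PO4, 2-methyl-2-butene, t-BuOH–H2O, rt
Reagents that add atoms: sodium chlorite, [Na+].[O-]Cl=O
Why: Pinnick oxidation of the aldehyde; the alkene scavenger removes hypochlorous acid, which would otherwise chlorinate the electron-rich ring.

Step 14
Reactants: 26 3,4-bis(benzyloxy)-6-methoxy-2-methylbenzoic acid; 18 benzyl 4-[(2,4-dihydroxy-6-methylbenzoyl)oxy]-2-hydroxy-6-methylbenzoate
Product: 28 benzyl 4-{[4-({3,4-bis(benzyloxy)-6-methoxy-2-methylbenzoyl}oxy)-2-hydroxy-6-methylbenzoyl]oxy}-2-hydroxy-6-methylbenzoate, via mixed anhydride 27 (not isolated)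
Conditions: (CF3CO)2O, toluene, 0 °C → rt
Reagents that add atoms: trifluoroacetic anhydride, O=C(OC(=O)C(F)(F)F)C(F)(F)F (the CF3CO group, present only in 27)
Why: Second depside esterification by mixed-anhydride activation; of the three hydroxyls of 18 only the ring B 4-OH lacks a hydrogen bond to an ortho carbonyl, so it should be acylated selectively, and the conditions are acidic and base-free, which the existing depside ester tolerates.

Step 15
Reactants: 28 benzyl 4-{[4-({3,4-bis(benzyloxy)-6-methoxy-2-methylbenzoyl}oxy)-2-hydroxy-6-methylbenzoyl]oxy}-2-hydroxy-6-methylbenzoate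
Product: 29 4-{[4-({3,4-dihydroxy-6-methoxy-2-methylbenzoyl}oxy)-2-hydroxy-6-methylbenzoyl]oxy}-2-hydroxy-6-methylbenzoic acid (the target)
Conditions: H2 (1 atm), Pd/C, EtOAc–THF, rt
Reagents that add atoms: none
Why: Hydrogenolysis of two benzyl ethers and the benzyl ester in one neutral operation; aryl esters are not reduced, and work-up under inert gas protects the catechol.

## Compound list

1 | 2,3-butanedione | CC(=O)C(C)=O | starting material
2 | benzyl (triphenylphosphoranylidene)acetate | O=C(OCc1ccccc1)C=P(c1ccccc1)(c1ccccc1)c1ccccc1 | starting material
3 | benzyl (2E)-3-methyl-4-oxopent-2-enoate | CC(=O)/C(C)=C/C(=O)OCc1ccccc1 | intermediate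
4 | benzyl (2E)-6,6,6-trifluoro-3-methyl-4,6-dioxohex-2-enoate (trifluoroacetyl diketone, drawn as the diketo tautomer) | O=C(OCc1ccccc1)/C=C(\C)C(=O)CC(=O)C(F)(F)F | intermediate (not isolated)
5 | benzyl (2E)-5-diazo-3-methyl-4-oxopent-2-enoate | O=C(OCc1ccccc1)/C=C(\C)C(=O)C=[N+]=[N-] | intermediate
6 | 3-phenylisoxazole | c1ccc(-c2ccon2)cc1 | starting material
7 | triisopropylsilyl chloride | CC(C)[Si](Cl)(C(C)C)C(C)C | starting material
8 | lithium ethynolate | [Li+].[O-]C#C | intermediate (not isolated)
9 | (triisopropylsilyloxy)ethyne | C#CO[Si](C(C)C)(C(C)C)C(C)C | intermediate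
10 | benzyl (2E)-3-methyl-5-oxopenta-2,4-dienoate (vinylketene) | O=C=C/C(C)=C/C(=O)OCc1ccccc1 | intermediate (not isolated)
11 | benzyl (2E)-3-[4-oxo-2-(triisopropylsilyloxy)cyclobut-2-en-1-yl]but-2-enoate (cyclobutenone, racemic) | O=C1C=C(O[Si](C(C)C)(C(C)C)C(C)C)C1/C(C)=C/C(=O)OCc1ccccc1 | intermediate (not isolated)
12 | benzyl (2E,4E)-3-methyl-7-oxo-5-(triisopropylsilyloxy)hepta-2,4,6-trienoate (dienylketene) | O=C=C/C(O[Si](C(C)C)(C(C)C)C(C)C)=C\C(C)=C\C(=O)OCc1ccccc1 | intermediate (not isolated)
13 | benzyl 2-hydroxy-6-methyl-4-(triisopropylsilyloxy)benzoate | Cc1cc(O[Si](C(C)C)(C(C)C)C(C)C)cc(O)c1C(=O)OCc1ccccc1 | intermediate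
14 | benzyl 2,4-dihydroxy-6-methylbenzoate (benzyl orsellinate) | Cc1cc(O)cc(O)c1C(=O)OCc1ccccc1 | intermediate
15 | 2-hydroxy-6-methyl-4-(triisopropylsilyloxy)benzoic acid | Cc1cc(O[Si](C(C)C)(C(C)C)C(C)C)cc(O)c1C(=O)O | intermediate
16 | 2-hydroxy-6-methyl-4-(triisopropylsilyloxy)benzoic trifluoroacetic anhydride | Cc1cc(O[Si](C(C)C)(C(C)C)C(C)C)cc(O)c1C(=O)OC(=O)C(F)(F)F | intermediate (not isolated)
17 | benzyl 2-hydroxy-4-{[2-hydroxy-6-methyl-4-(triisopropylsilyloxy)benzoyl]oxy}-6-methylbenzoate | Cc1cc(O[Si](C(C)C)(C(C)C)C(C)C)cc(O)c1C(=O)Oc1cc(C)c(C(=O)OCc2ccccc2)c(O)c1 | intermediate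
18 | benzyl 4-[(2,4-dihydroxy-6-methylbenzoyl)oxy]-2-hydroxy-6-methylbenzoate | Cc1cc(O)cc(O)c1C(=O)Oc1cc(C)c(C(=O)OCc2ccccc2)c(O)c1 | intermediate
19 | 4-methoxy-2-methylphenol | COc1ccc(O)c(C)c1 | starting material
20 | 2-hydroxy-5-methoxy-3-methylbenzaldehyde | COc1cc(C)c(O)c(C=O)c1 | intermediate
21 | 2-hydroxy-5-methoxy-3-methylphenyl formate | COc1cc(C)c(O)c(OC=O)c1 | intermediate (not isolated)
22 | 5-methoxy-3-methylbenzene-1,2-diol | COc1cc(C)c(O)c(O)c1 | intermediate
23 | 1,2-bis(benzyloxy)-5-methoxy-3-methylbenzene | COc1cc(C)c(OCc2ccccc2)c(OCc2ccccc2)c1 | intermediate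
24 | N-{[3,4-bis(benzyloxy)-6-methoxy-2-methylphenyl]methylidene}-N-methylmethanaminium chloride | COc1cc(OCc2ccccc2)c(OCc2ccccc2)c(C)c1C=[N+](C)C.[Cl-] | intermediate (not isolated)
25 | 3,4-bis(benzyloxy)-6-methoxy-2-methylbenzaldehyde | COc1cc(OCc2ccccc2)c(OCc2ccccc2)c(C)c1C=O | intermediate
26 | 3,4-bis(benzyloxy)-6-methoxy-2-methylbenzoic acid | COc1cc(OCc2ccccc2)c(OCc2ccccc2)c(C)c1C(=O)O | intermediate
27 | 3,4-bis(benzyloxy)-6-methoxy-2-methylbenzoic trifluoroacetic anhydride | COc1cc(OCc2ccccc2)c(OCc2ccccc2)c(C)c1C(=O)OC(=O)C(F)(F)F | intermediate (not isolated)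
28 | benzyl 4-{[4-({3,4-bis(benzyloxy)-6-methoxy-2-methylbenzoyl}oxy)-2-hydroxy-6-methylbenzoyl]oxy}-2-hydroxy-6-methylbenzoate | COc1cc(OCc2ccccc2)c(OCc2ccccc2)c(C)c1C(=O)Oc1cc(C)c(C(=O)Oc2cc(C)c(C(=O)OCc3ccccc3)c(O)c2)c(O)c1 | intermediate
29 | 4-{[4-({3,4-dihydroxy-6-methoxy-2-methylbenzoyl}oxy)-2-hydroxy-6-methylbenzoyl]oxy}-2-hydroxy-6-methylbenzoic acid | COc1cc(O)c(O)c(C)c1C(=O)Oc1cc(C)c(C(=O)Oc2cc(C)c(C(=O)O)c(O)c2)c(O)c1 | target

## Step count and risks

Total: 15 steps. Longest linear sequence: 8 steps (1, 2, 4, 6, 7, 8, 14, 15). The ring A branch (steps 9 to 13) and the ynol ether (step 3) are convergent.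

**Step 4 (key step).**
- Risk: light-induced E to Z isomerisation of the enoate in 5, 10 or 11. Once the ester is cis to the ketene, the ketene can be trapped internally as a pyranone or the 6π closure is slowed, and the ketene is lost to dimers. Hydrolysis or oligomerisation of 9 during the irradiation is the second risk.
- Fallback: this gives up the ring construction and is the only fallback that does not start from a compound of the route. It sets out from purchased 2,4-dihydroxy-6-methylbenzoic acid F1 together with 7. Alkylation of the carboxylate of F1 with benzyl bromide and KHCO3 in DMF should give 14. Silylation of 14 with 7 and imidazole at the unchelated 4-OH returns 13.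

**Step 3.**
- Risk: silylation of 8 at carbon instead of oxygen, which is easier for the unsubstituted ynolate; addition of n-BuLi to the C=N bond of 6 in competition with ring deprotonation; and loss of the terminal ynol ether on isolation.
- Fallback: this replaces the silyl ynol ether by an alkyl one and sets out from 5. Irradiation of 5 with tert-butoxyethyne F2 should give benzyl 4-tert-butoxy-2-hydroxy-6-methylbenzoate F3 by the same annulation. CF3CO2H in CH2Cl2 removes the tert-butyl group and comes back at 14. For ring B, hydrogenolysis of F3 gives 4-tert-butoxy-2-hydroxy-6-methylbenzoic acid F4. Carbodiimide coupling of F4 with 14 (EDC·HCl, DMAP) gives benzyl 4-[(4-tert-butoxy-2-hydroxy-6-methylbenzoyl)oxy]-2-hydroxy-6-methylbenzoate F5, and CF3CO2H comes back at 18.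

**Step 2.**
- Risk: Michael addition of the lithium enolate to unreacted 3, or deprotonation at the C3 methyl, before the acylation takes place.
- Fallback: this avoids any metal enolate and sets out from 3. Heating 3 with N,N-dimethylformamide dimethyl acetal should give the enaminone benzyl (2E,5E)-6-(dimethylamino)-3-methyl-4-oxohexa-2,5-dienoate F6. Tosyl azide adds to the enamine double bond of F6, and fragmentation of the triazoline comes back at 5.

**Step 7.**
- Risk: self-acylation of 15 through its free 2-OH, trifluoroacetylation of the phenol partner that stalls the coupling, or acid-induced loss of the silyl group followed by oligomer formation.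
- Fallback: this protects the 2-OH and sets out from 13. Methoxymethyl chloride and i-Pr2NEt give benzyl 2-(methoxymethoxy)-6-methyl-4-(triisopropylsilyloxy)benzoate F7. Hydrogenolysis gives 2-(methoxymethoxy)-6-methyl-4-(triisopropylsilyloxy)benzoic acid F8. Coupling of F8 with 14 (EDC·HCl, DMAP, CH2Cl2) gives benzyl 2-hydroxy-4-{[2-(methoxymethoxy)-6-methyl-4-(triisopropylsilyloxy)benzoyl]oxy}-6-methylbenzoate F9. Brief CF3CO2H in CH2Cl2 at 0 °C removes the acetal and comes back at 17.

**Step 14.**
- Risk: acylation of a chelated hydroxyl or double acylation of 18, acid-promoted exchange of the depside ester already present, and slow reaction of the hindered acid.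
- Fallback: this reverses the order of assembly and sets out from 15. Allyl bromide and KHCO3 in DMF give allyl 2-hydroxy-6-methyl-4-(triisopropylsilyloxy)benzoate F10. Buffered Bu4NF gives allyl 2,4-dihydroxy-6-methylbenzoate F11. Coupling of F11 with 26 under the conditions of step 7 gives allyl 4-{[3,4-bis(benzyloxy)-6-methoxy-2-methylbenzoyl]oxy}-2-hydroxy-6-methylbenzoate F12. Pd(PPh3)4 with PhSiH3 removes the allyl group and gives 4-{[3,4-bis(benzyloxy)-6-methoxy-2-methylbenzoyl]oxy}-2-hydroxy-6-methylbenzoic acid F13. Coupling of F13 with 14 comes back at 28, each acylation then meeting a phenol with only one unchelated hydroxyl.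

## Further compounds

F1 | step 4 | 2,4-dihydroxy-6-methylbenzoic acid (orsellinic acid) | Cc1cc(O)cc(O)c1C(=O)O
F2 | step 3 | tert-butoxyethyne | C#COC(C)(C)C
F3 | step 3 | benzyl 4-tert-butoxy-2-hydroxy-6-methylbenzoate | Cc1cc(OC(C)(C)C)cc(O)c1C(=O)OCc1ccccc1
F4 | step 3 | 4-tert-butoxy-2-hydroxy-6-methylbenzoic acid | Cc1cc(OC(C)(C)C)cc(O)c1C(=O)O
F5 | step 3 | benzyl 4-[(4-tert-butoxy-2-hydroxy-6-methylbenzoyl)oxy]-2-hydroxy-6-methylbenzoate | Cc1cc(OC(C)(C)C)cc(O)c1C(=O)Oc1cc(C)c(C(=O)OCc2ccccc2)c(O)c1
F6 | step 2 | benzyl (2E,5E)-6-(dimethylamino)-3-methyl-4-oxohexa-2,5-dienoate | CN(C)/C=C/C(=O)/C(C)=C/C(=O)OCc1ccccc1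
F7 | step 7 | benzyl 2-(methoxymethoxy)-6-methyl-4-(triisopropylsilyloxy)benzoate | COCOc1cc(O[Si](C(C)C)(C(C)C)C(C)C)cc(C)c1C(=O)OCc1ccccc1
F8 | step 7 | 2-(methoxymethoxy)-6-methyl-4-(triisopropylsilyloxy)benzoic acid | COCOc1cc(O[Si](C(C)C)(C(C)C)C(C)C)cc(C)c1C(=O)O
F9 | step 7 | benzyl 2-hydroxy-4-{[2-(methoxymethoxy)-6-methyl-4-(triisopropylsilyloxy)benzoyl]oxy}-6-methylbenzoate | COCOc1cc(O[Si](C(C)C)(C(C)C)C(C)C)cc(C)c1C(=O)Oc1cc(C)c(C(=O)OCc2ccccc2)c(O)c1
F10 | step 14 | allyl 2-hydroxy-6-methyl-4-(triisopropylsilyloxy)benzoate | C=CCOC(=O)c1c(C)cc(O[Si](C(C)C)(C(C)C)C(C)C)cc1O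
F11 | step 14 | allyl 2,4-dihydroxy-6-methylbenzoate | C=CCOC(=O)c1c(C)cc(O)cc1O
F12 | step 14 | allyl 4-{[3,4-bis(benzyloxy)-6-methoxy-2-methylbenzoyl]oxy}-2-hydroxy-6-methylbenzoate | COc1cc(OCc2ccccc2)c(OCc2ccccc2)c(C)c1C(=O)Oc1cc(C)c(C(=O)OCC=C)c(O)c1
F13 | step 14 | 4-{[3,4-bis(benzyloxy)-6-methoxy-2-methylbenzoyl]oxy}-2-hydroxy-6-methylbenzoic acid | COc1cc(OCc2ccccc2)c(OCc2ccccc2)c(C)c1C(=O)Oc1cc(C)c(C(=O)O)c(O)c1
A1 | alternative 1 | benzyl 4-{[4-({3,4-bis(benzyloxy)-6-methoxy-2-methylbenzoyl}oxy)-2-hydroxy-6-methylbenzoyl]oxy}-2-hydroxy-6-methylbenzoate (identical with 28) | COc1cc(OCc2ccccc2)c(OCc2ccccc2)c(C)c1C(=O)Oc1cc(C)c(C(=O)Oc2cc(C)c(C(=O)OCc3ccccc3)c(O)c2)c(O)c1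
A2 | alternative 1 | 1,2-bis(benzyloxy)-4-iodo-5-methoxy-3-methylbenzene | COc1cc(OCc2ccccc2)c(OCc2ccccc2)c(C)c1I
A3 | alternative 1 | benzyl 4-[(2,4-dihydroxy-6-methylbenzoyl)oxy]-2-hydroxy-6-methylbenzoate (identical with 18) | Cc1cc(O)cc(O)c1C(=O)Oc1cc(C)c(C(=O)OCc2ccccc2)c(O)c1
A4 | alternative 1 | carbon monoxide | [C-]#[O+]
A5 | alternative 2 | benzyl trans-6-methyl-2,4-dioxocyclohexane-1-carboxylate (racemic) | C[C@@H]1CC(=O)CC(=O)[C@H]1C(=O)OCc1ccccc1
A6 | alternative 2 | benzyl acetoacetate | CC(=O)CC(=O)OCc1ccccc1
A7 | alternative 2 | ethyl (E)-but-2-enoate (ethyl crotonate) | C/C=C/C(=O)OCC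
A8 | alternative 3 | benzyl 2-(benzyloxy)-4-[(2,4-dihydroxy-6-methylbenzoyl)oxy]-6-methylbenzoate | Cc1cc(O)cc(O)c1C(=O)Oc1cc(C)c(C(=O)OCc2ccccc2)c(OCc2ccccc2)c1
A9 | alternative 3 | benzyl 2-(benzyloxy)-4-(but-2-ynoyloxy)-6-methylbenzoate | CC#CC(=O)Oc1cc(C)c(C(=O)OCc2ccccc2)c(OCc2ccccc2)c1
A10 | alternative 3 | 1-methoxy-1,3-bis(trimethylsilyloxy)buta-1,3-diene | COC(O[Si](C)(C)C)=CC(=C)O[Si](C)(C)C
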